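**Strategy.** Everything rests on opening rings A and B together. An intramolecular Diels–Alder reaction of an acyclic 1,7,9-decatrien-3-one forms the C5–C10 ring-fusion bond and the C1–C2 bond in one operation: the isopropenyl ketone (C1=C10, C20 methyl, C9 carbonyl) adds to a C2=C3–C4=C5 diene carrying one C4 methyl group. The step exploits the unfunctionalised cyclohexane ring A, fused to ring B at quaternary C10 beside oxygenated C9. A syn-aldol pair on the tether (C7–OSiEt3, C8–CH3) fixes the absolute sense at C5 and C10; C7–O later directs the C8/C9 epoxidation and ends as the ketone. Hydromethylation of C3=C4 completes the gem-dimethyl group, and a chiral C11–C16 alkynyl carbinol supplies both spiro ethers.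

Key step: step 5

Remark: atoms are numbered as in labdane (C1–C20; C17 = methyl on C8, C20 = methyl on C10); α/β denote the lower/upper face of the decalin in its usual orientation; the target is read as (5S,8R,9S,10S,13R).

**Step 1**
Reactants: 1 pent-3-yn-1-ol; 2 bromoethene
Product: 4 (3E)-4-methylhexa-3,5-dien-1-ol, via alkenylzirconocene chloride 3 (not isolated)
Conditions: Cp2Zr(H)Cl (2.2 equiv), THF, rt → 40 °C; then ZnCl2 (1.1 equiv), Pd(PPh3)4 (3 mol %), 2, rt
Reagents that add atoms: none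
Why: syn-hydrozirconation should place zirconium on the methyl-bearing alkyne carbon, and the zinc-assisted Negishi coupling with bromoethene proceeds with retention, which fixes the 3E geometry of the diene.

**Step 2**
Reactants: 4 (3E)-4-methylhexa-3,5-dien-1-ol
Product: 5 (3E)-4-methylhexa-3,5-dienal
Conditions: Dess–Martin periodinane, NaHCO3, CH2Cl2, 0 °C; used at once
Reagents that add atoms: none
Why: Dess–Martin oxidation under buffered, non-acidic conditions should give the β,γ-unsaturated aldehyde without migration of the double bond into conjugation.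

**Step 3**
Reactants: 6 2-methylpent-1-en-3-one; 5 (3E)-4-methylhexa-3,5-dienal
Product: 9 (4R,5S,7E)-5-hydroxy-2,4,8-trimethyldeca-1,7,9-trien-3-one, via Z-enol diisopinocampheylborinate 7 (not isolated), via boron aldolate 8 (not isolated)
Conditions: (+)-Ipc2BOTf (1.3 equiv), i-Pr2NEt, CH2Cl2, −78 °C; 5, −78 → −20 °C; then pH 7 buffer, MeOH, H2O2, 0 °C
Reagents that add atoms: none
Why: Paterson boron aldol reaction, in which the Z-enol borinate of the ethyl ketone reacts through a chair Zimmerman–Traxler transition state to give the syn adduct, and the isopinocampheyl ligands (re-face attack on the aldehyde expected for this reagent with ethyl ketones, otherwise its antipode is used) set 4R,5S.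

**Step 4**
Reactants: 9 (4R,5S,7E)-5-hydroxy-2,4,8-trimethyldeca-1,7,9-trien-3-one
Product: 10 (4R,5S,7E)-2,4,8-trimethyl-5-[(triethylsilyl)oxy]deca-1,7,9-trien-3-one
Conditions: Et3SiCl, imidazole, DMF, 0 °C
Reagents that add atoms: chlorotriethylsilane, CC[Si](Cl)(CC)CC
Why: silylation of the secondary alcohol blocks retro-aldol cleavage at the temperature of the next step and provides the bulky equatorial substituent for the cycloaddition.

**Step 5**
Reactants: 10 (4R,5S,7E)-2,4,8-trimethyl-5-[(triethylsilyl)oxy]deca-1,7,9-trien-3-one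
Product: 11 (2R,3S,4aS,8aS)-2,5,8a-trimethyl-3-[(triethylsilyl)oxy]-3,4,4a,7,8,8a-hexahydronaphthalen-1(2H)-one
Conditions: PhMe (0.01 M), BHT (5 mol %), 150 °C, sealed tube
Reagents that add atoms: none
Why: Thermal concerted [4+2] cycloaddition, a type 1 intramolecular Diels–Alder reaction of a 1,7,9-decatrien-3-one, in which the C9-carbonyl-activated isopropenyl group adds across the C2=C3–C4=C5 diene. Ring B closes as the six-membered carbocycle C5–C6–C7–C8–C9–C10 in the fused mode imposed by the four-atom tether (bond C5–C10), and ring A is the cyclohexene made by the cycloaddition itself (bonds C5–C10 and C1–C2, suprafacial on both partners, leaving C3=C4). The trans ring fusion (10β-methyl, 5α-H) should come from the anti (tether-exo) transition state with a chair-like tether, expected to be preferred because the α-methyl group of the dienophile removes the usual endo bias of the carbonyl, while the syn mode pushes the branched C8–C9 segment under the C4-methyl-bearing diene. The absolute sense at C5 and C10 (both S) is relayed from the aldol centres, since only one anti transition state keeps C7–OSiEt3 and C8–CH3 equatorial and the other forces C8–CH3 into a syn-pentane clash with the C10 methyl group. The step therefore needs trans over cis fusion and one π-face, both secured by the substituents on tether and dienophile, and the E geometry of C4=C5 ties the C5 configuration to that of C10.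

**Step 6**
Reactants: 11 (2R,3S,4aS,8aS)-2,5,8a-trimethyl-3-[(triethylsilyl)oxy]-3,4,4a,7,8,8a-hexahydronaphthalen-1(2H)-one
Product: 13 (2R,3S,4aS,8aS)-2,5,5,8a-tetramethyl-3-[(triethylsilyl)oxy]octahydronaphthalen-1(2H)-one, via sulfonylhydrazide adduct 12 (not isolated)
Conditions: Fe(acac)3 (50 mol %), PhSiH3, CH2=NNHTs (3 equiv), THF/MeOH, rt; then MeOH, 60 °C
Reagents that add atoms: formaldehyde N-tosylhydrazone, C=NNS(=O)(=O)c1ccc(C)cc1
Why: iron-hydride hydrogen-atom transfer (olefin hydromethylation) gives the tertiary C4 radical, which adds to the formaldehyde hydrazone, and thermal loss of sulfinate and N2 leaves the second C4 methyl group; no stereocentre is created because C4 becomes gem-dimethyl.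

**Step 7**
Reactants: 13 (2R,3S,4aS,8aS)-2,5,5,8a-tetramethyl-3-[(triethylsilyl)oxy]octahydronaphthalen-1(2H)-one
Product: 15 (3S,4aS,8aS)-2,5,5,8a-tetramethyl-3-[(triethylsilyl)oxy]-3,4,4a,5,6,7,8,8a-octahydronaphthalen-1-yl trifluoromethanesulfonate, via potassium enolate 14 (not isolated)
Conditions: KN(SiMe3)2, THF, −78 °C; PhNTf2, −78 → 0 °C
Reagents that add atoms: N-phenylbis(trifluoromethanesulfonimide), O=S(=O)(N(c1ccccc1)S(=O)(=O)C(F)(F)F)C(F)(F)F
Why: enol triflate formation, regiospecific because the C9 ketone can enolise only toward C8 (C10 is quaternary), while the equatorial C7–O bond lies near the enolate plane and should resist β-elimination.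

**Step 8**
Reactants: 16 2-bromoprop-2-en-1-ol; 17 ethynyltrimethylsilane
Product: 18 2-methylidene-4-(trimethylsilyl)but-3-yn-1-ol
Conditions: PdCl2(PPh3)2 (2 mol %), CuI (4 mol %), Et3N, THF, rt
Reagents that add atoms: none
Why: Sonogashira coupling of the alkenyl bromide with the terminal alkyne assembles C13–C16 with C14≡C15 in place.

**Step 9**
Reactants: 18 2-methylidene-4-(trimethylsilyl)but-3-yn-1-ol
Product: 19 [(2R)-2-[(trimethylsilyl)ethynyl]oxiran-2-yl]methanol
Conditions: Ti(Oi-Pr)4 (10 mol %), D-(−)-diethyl tartrate (12 mol %), t-BuOOH, 4 Å molecular sieves, CH2Cl2, −20 °C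
Reagents that add atoms: tert-butyl hydroperoxide, CC(C)(C)OO
Why: Sharpless asymmetric epoxidation of a 2-substituted allylic alcohol, where the D-(−)-tartrate ligand should deliver oxygen to the face that gives the 2R epoxide and thus the oxygen-bearing C13 stereocentre of the target.

**Step 10**
Reactants: 19 [(2R)-2-[(trimethylsilyl)ethynyl]oxiran-2-yl]methanol
Product: 20 tert-butyldiphenyl{[(2S)-2-[(trimethylsilyl)ethynyl]oxiran-2-yl]methoxy}silane
Conditions: t-BuPh2SiCl, imidazole, CH2Cl2, 0 °C → rt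
Reagents that add atoms: tert-butyl(chloro)diphenylsilane, CC(C)(C)[Si](Cl)(c1ccccc1)c1ccccc1
Why: silylation of the primary alcohol (C16–O) prevents Payne rearrangement in the next basic step and masks this oxygen until the end; the descriptor changes only through priority rules.

**Step 11**
Reactants: 20 tert-butyldiphenyl{[(2S)-2-[(trimethylsilyl)ethynyl]oxiran-2-yl]methoxy}silane
Product: 22 (3R)-3-{[(tert-butyldiphenylsilyl)oxy]methyl}-5-(trimethylsilyl)pent-1-en-4-yn-3-ol, via sulfonium betaine 21 (not isolated)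
Conditions: Me3S+ I− (3 equiv), n-BuLi (2.9 equiv), THF, −10 °C; then 20, −10 °C → rt
Reagents that add atoms: trimethylsulfonium iodide, C[S+](C)C.[I-]
Why: one-carbon homologation of a terminal epoxide to an allylic alcohol, in which dimethylsulfonium methylide opens the oxirane at its CH2 carbon (C12) and the betaine eliminates dimethyl sulfide; the C13–O bond is untouched, so the configuration is retained.

**Step 12**
Reactants: 22 (3R)-3-{[(tert-butyldiphenylsilyl)oxy]methyl}-5-(trimethylsilyl)pent-1-en-4-yn-3-ol; 15 enol triflate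
Product: 24 (13R)-16-[(tert-butyldiphenylsilyl)oxy]-7β-[(triethylsilyl)oxy]-15-(trimethylsilyl)labd-8-en-14-yn-13-ol, via B-alkyl-9-BBN 23 (not isolated)
Conditions: 9-BBN (1.5 equiv), THF, 0 °C → rt; then 15, Pd(dppf)Cl2 (10 mol %), AsPh3 (10 mol %), Cs2CO3, DMF/H2O, 50 °C
Reagents that add atoms: none
Why: B-alkyl Suzuki–Miyaura coupling, in which anti-Markovnikov hydroboration of the vinyl group (the silyl alkyne and the hindered tertiary hydroxyl should not compete) gives the C11 borane that couples with the alkenyl triflate to form C9–C11 and the tetrasubstituted C8=C9 olefin.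

**Step 13**
Reactants: 24 (13R)-16-[(tert-butyldiphenylsilyl)oxy]-7β-[(triethylsilyl)oxy]-15-(trimethylsilyl)labd-8-en-14-yn-13-ol
Product: 25 (13R)-16-[(tert-butyldiphenylsilyl)oxy]-15-(trimethylsilyl)labd-8-en-14-yne-7β,13-diol
Conditions: HF·pyridine, pyridine, THF, 0 °C
Reagents that add atoms: none
Why: selective fluoride cleavage of the secondary triethylsilyl ether, which the primary tert-butyldiphenylsilyl ether and the C-silyl alkyne should survive, frees the allylic 7β-hydroxyl under buffered conditions that avoid allylic ionisation.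

**Step 14**
Reactants: 25 (13R)-16-[(tert-butyldiphenylsilyl)oxy]-15-(trimethylsilyl)labd-8-en-14-yne-7β,13-diol
Product: 27 (13R)-16-[(tert-butyldiphenylsilyl)oxy]-9α,13-epoxy-15-(trimethylsilyl)labd-14-yne-7β,8β-diol, via 8β,9β-epoxide 26 (not isolated)
Conditions: VO(acac)2 (5 mol %), t-BuOOH, CH2Cl2, 0 °C → rt; then camphorsulfonic acid (10 mol %)
Reagents that add atoms: tert-butyl hydroperoxide, CC(C)(C)OO
Why: hydroxyl-directed vanadium-catalysed epoxidation should place the oxirane syn to the allylic 7β-hydroxyl (β face, overriding the C10 methyl group), and acid then triggers 5-exo, trans-diaxial opening at C9 by the C13 hydroxyl with inversion, which sets 9α-O–C13 and leaves the 8β-hydroxyl with 8α-methyl.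

**Step 15**
Reactants: 27 (13R)-16-[(tert-butyldiphenylsilyl)oxy]-9α,13-epoxy-15-(trimethylsilyl)labd-14-yne-7β,8β-diol
Product: 29 (13R)-8β-acetoxy-16-[(tert-butyldiphenylsilyl)oxy]-9α,13-epoxy-15-(trimethylsilyl)labd-14-yn-7β-ol, via cyclic orthoacetate 28 (not isolated)
Conditions: MeC(OMe)3, pyridinium p-toluenesulfonate (cat.), CH2Cl2, rt; then AcOH/H2O (4:1), 0 °C
Reagents that add atoms: trimethyl orthoacetate, COC(C)(OC)OC; water, O
Why: cyclic orthoester formation on the cis-7β,8β-diol followed by stereoelectronically controlled hydrolysis, which opens the hemi-orthoester to the axial ester and so acetylates the hindered tertiary axial C8 oxygen while freeing the equatorial C7 hydroxyl.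

**Step 16**
Reactants: 29 (13R)-8β-acetoxy-16-[(tert-butyldiphenylsilyl)oxy]-9α,13-epoxy-15-(trimethylsilyl)labd-14-yn-7β-ol
Product: 30 (13R)-8β-acetoxy-16-[(tert-butyldiphenylsilyl)oxy]-9α,13-epoxy-15-(trimethylsilyl)labd-14-yn-7-one
Conditions: Dess–Martin periodinane, NaHCO3, CH2Cl2, 0 °C → rt
Reagents that add atoms: none
Why: Dess–Martin oxidation of the only free (secondary) alcohol gives the C7 ketone and removes the possibility of acetyl migration from O8 to O7.

**Step 17**
Reactants: 30 (13R)-8β-acetoxy-16-[(tert-butyldiphenylsilyl)oxy]-9α,13-epoxy-15-(trimethylsilyl)labd-14-yn-7-one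
Product: 31 (13R)-8β-acetoxy-9α,13-epoxy-16-hydroxylabd-14-yn-7-one
Conditions: Bu4NF, AcOH, THF, 0 °C → rt
Reagents that add atoms: none
Why: fluoride-mediated cleavage of both the O-silyl ether and the alkynyl C–Si bond, buffered with acetic acid so that the tertiary α-acetoxy ketone should survive.

**Step 18**
Reactants: 31 (13R)-8β-acetoxy-9α,13-epoxy-16-hydroxylabd-14-yn-7-one
Product: 32 (5S,8R,9S,10S,13R)-8-acetoxy-9,13:15,16-diepoxylabd-14-en-7-one
Conditions: Mo(CO)6 (30 mol %), Et3N, Et2O, hν (350 nm), rt; chromatography on Et3N-deactivated silica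
Reagents that add atoms: none
Why: alkynol endo-cycloisomerisation through a molybdenum vinylidene (McDonald type), in which the C16 hydroxyl adds to C15 to give the 2,3-dihydrofuran under basic conditions that should preserve the acid-labile spiro enol ether; no stereocentre is touched.

**Compound list**

1 | pent-3-yn-1-ol | CC#CCCO | starting material
2 | bromoethene | C=CBr | starting material
3 | [(2E)-5-(chlorozirconocenyloxy)pent-2-en-2-yl]zirconocene chloride | C/C(=C\CCO[Zr](Cl)(C1C=CC=C1)C1C=CC=C1)[Zr](Cl)(C1C=CC=C1)C1C=CC=C1 | intermediate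
4 | (3E)-4-methylhexa-3,5-dien-1-ol | OCC/C=C(\C)C=C | intermediate
5 | (3E)-4-methylhexa-3,5-dienal | O=CC/C=C(\C)C=C | intermediate
6 | 2-methylpent-1-en-3-one | CCC(=O)C(C)=C | starting material
7 | (Z)-enol diisopinocampheylborinate of 6 | C/C=C(\OB([C@H]1C[C@H]2C[C@@H]([C@@H]1C)C2(C)C)[C@H]3C[C@H]4C[C@@H]([C@@H]3C)C4(C)C)C(C)=C | intermediate
8 | O-diisopinocampheylboryl aldolate of 9 | C=C(C)C(=O)[C@H](C)[C@@H](OB([C@H]1C[C@H]2C[C@@H]([C@@H]1C)C2(C)C)[C@H]3C[C@H]4C[C@@H]([C@@H]3C)C4(C)C)C/C=C(\C)C=C | intermediate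
9 | (4R,5S,7E)-5-hydroxy-2,4,8-trimethyldeca-1,7,9-trien-3-one | C=C(C)C(=O)[C@H](C)[C@@H](O)C/C=C(\C)C=C | intermediate
10 | (4R,5S,7E)-2,4,8-trimethyl-5-[(triethylsilyl)oxy]deca-1,7,9-trien-3-one | C=C(C)C(=O)[C@H](C)[C@@H](O[Si](CC)(CC)CC)C/C=C(\C)C=C | intermediate
11 | (2R,3S,4aS,8aS)-2,5,8a-trimethyl-3-[(triethylsilyl)oxy]-3,4,4a,7,8,8a-hexahydronaphthalen-1(2H)-one | C[C@@H]1[C@@H](O[Si](CC)(CC)CC)C[C@H]2C(C)=CCC[C@]2(C)C1=O | intermediate
12 | N′-tosylhydrazinomethyl adduct at C4 of 11 (C4 epimers) | C[C@@H]1[C@@H](O[Si](CC)(CC)CC)C[C@H]2C(C)(CNNS(=O)(=O)c3ccc(C)cc3)CCC[C@]2(C)C1=O | intermediate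
13 | (2R,3S,4aS,8aS)-2,5,5,8a-tetramethyl-3-[(triethylsilyl)oxy]octahydronaphthalen-1(2H)-one | C[C@@H]1[C@@H](O[Si](CC)(CC)CC)C[C@H]2C(C)(C)CCC[C@]2(C)C1=O | intermediate
14 | potassium C8=C9 enolate of 13 | CC[Si](CC)(CC)O[C@H]1C[C@H]2C(C)(C)CCC[C@]2(C)C([O-])=C1C.[K+] | intermediate
15 | (3S,4aS,8aS)-2,5,5,8a-tetramethyl-3-[(triethylsilyl)oxy]-3,4,4a,5,6,7,8,8a-octahydronaphthalen-1-yl trifluoromethanesulfonate | CC[Si](CC)(CC)O[C@H]1C[C@H]2C(C)(C)CCC[C@]2(C)C(OS(=O)(=O)C(F)(F)F)=C1C | intermediate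
16 | 2-bromoprop-2-en-1-ol | OCC(Br)=C | starting material
17 | ethynyltrimethylsilane | C#C[Si](C)(C)C | starting material
18 | 2-methylidene-4-(trimethylsilyl)but-3-yn-1-ol | OCC(=C)C#C[Si](C)(C)C | intermediate
19 | [(2R)-2-[(trimethylsilyl)ethynyl]oxiran-2-yl]methanol | OC[C@]1(C#C[Si](C)(C)C)CO1 | intermediate
20 | tert-butyldiphenyl{[(2S)-2-[(trimethylsilyl)ethynyl]oxiran-2-yl]methoxy}silane | CC(C)(C)[Si](c1ccccc1)(c1ccccc1)OC[C@]2(C#C[Si](C)(C)C)CO2 | intermediate
21 | sulfonium betaine from ylide opening of 20 at the oxirane CH2 | C[S+](C)CC[C@@]([O-])(C#C[Si](C)(C)C)CO[Si](c1ccccc1)(c1ccccc1)C(C)(C)C | intermediate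
22 | (3R)-3-{[(tert-butyldiphenylsilyl)oxy]methyl}-5-(trimethylsilyl)pent-1-en-4-yn-3-ol | C=C[C@@](O)(C#C[Si](C)(C)C)CO[Si](c1ccccc1)(c1ccccc1)C(C)(C)C | intermediate
23 | 9-BBN adduct of 22 (boron on C11) | B1(C2CCCC1CCC2)CC[C@@](O)(C#C[Si](C)(C)C)CO[Si](c3ccccc3)(c3ccccc3)C(C)(C)C | intermediate
24 | (13R)-16-[(tert-butyldiphenylsilyl)oxy]-7β-[(triethylsilyl)oxy]-15-(trimethylsilyl)labd-8-en-14-yn-13-ol | CC[Si](CC)(CC)O[C@H]1C[C@H]2C(C)(C)CCC[C@]2(C)C(CC[C@@](O)(C#C[Si](C)(C)C)CO[Si](c3ccccc3)(c3ccccc3)C(C)(C)C)=C1C | intermediate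
25 | (13R)-16-[(tert-butyldiphenylsilyl)oxy]-15-(trimethylsilyl)labd-8-en-14-yne-7β,13-diol | O[C@H]1C[C@H]2C(C)(C)CCC[C@]2(C)C(CC[C@@](O)(C#C[Si](C)(C)C)CO[Si](c3ccccc3)(c3ccccc3)C(C)(C)C)=C1C | intermediate
26 | 8β,9β-epoxide of 25 | O[C@H]1C[C@H]2C(C)(C)CCC[C@]2(C)[C@@]3(CC[C@@](O)(C#C[Si](C)(C)C)CO[Si](c4ccccc4)(c4ccccc4)C(C)(C)C)O[C@@]13C | intermediate
27 | (13R)-16-[(tert-butyldiphenylsilyl)oxy]-9α,13-epoxy-15-(trimethylsilyl)labd-14-yne-7β,8β-diol | O[C@@]1(C)[C@@H](O)C[C@H]2C(C)(C)CCC[C@]2(C)[C@@]12CC[C@@](C#C[Si](C)(C)C)(CO[Si](c3ccccc3)(c3ccccc3)C(C)(C)C)O2 | intermediate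
28 | 7β,8β-O-(1-methoxyethylidene) orthoester of 27 | COC1(C)O[C@@]2(C)[C@@H](O1)C[C@H]3C(C)(C)CCC[C@]3(C)[C@@]24CC[C@@](C#C[Si](C)(C)C)(CO[Si](c5ccccc5)(c5ccccc5)C(C)(C)C)O4 | intermediate
29 | (13R)-8β-acetoxy-16-[(tert-butyldiphenylsilyl)oxy]-9α,13-epoxy-15-(trimethylsilyl)labd-14-yn-7β-ol | CC(=O)O[C@@]1(C)[C@@H](O)C[C@H]2C(C)(C)CCC[C@]2(C)[C@@]12CC[C@@](C#C[Si](C)(C)C)(CO[Si](c3ccccc3)(c3ccccc3)C(C)(C)C)O2 | intermediate
30 | (13R)-8β-acetoxy-16-[(tert-butyldiphenylsilyl)oxy]-9α,13-epoxy-15-(trimethylsilyl)labd-14-yn-7-one | CC(=O)O[C@@]1(C)C(=O)C[C@H]2C(C)(C)CCC[C@]2(C)[C@@]12CC[C@@](C#C[Si](C)(C)C)(CO[Si](c3ccccc3)(c3ccccc3)C(C)(C)C)O2 | intermediate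
31 | (13R)-8β-acetoxy-9α,13-epoxy-16-hydroxylabd-14-yn-7-one | CC(=O)O[C@@]1(C)C(=O)C[C@H]2C(C)(C)CCC[C@]2(C)[C@@]12CC[C@@](C#C)(CO)O2 | intermediate
32 | (5S,8R,9S,10S,13R)-8-acetoxy-9,13:15,16-diepoxylabd-14-en-7-one (CNP0165143.1) | CC(=O)O[C@@]1(C)C(=O)C[C@H]2C(C)(C)CCC[C@]2(C)[C@@]12CC[C@]1(C=COC1)O2 | target

**Totals.** Total step count: 18. Longest linear sequence: 14 steps (steps 1–7 and 12–18); steps 8–11 build the side-chain fragment.

**Steps most likely to fail**

Step 5. The cycloaddition may discriminate poorly between the anti (trans-fusing) and syn (cis-fusing) modes or between the two diene faces, or the trienone may oligomerise before it cyclises.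

Step 12. Oxidative addition and transmetalation at the alkenyl triflate, flanked by the quaternary C10 and the methyl-bearing C8, may be too slow, so that triflate hydrolysis and protodeboronation take over. The fallback sets out from 22 and 13 and replaces the cross-coupling by carbonyl addition and dehydration. Silylation of 22 (Et3SiOTf, 2,6-lutidine) would give the triethylsilyl ether F1, and hydroboration followed by iodinolysis (9-BBN; then I2, NaOMe) the primary iodide F2. Halogen–lithium exchange (t-BuLi, −78 °C) and addition of CeCl3 would give the organocerium reagent F3, which should add to the hindered ketone 13 to give the C9 tertiary alcohol F4. Dehydration (SOCl2, pyridine) toward C8 would give the bis(triethylsilyl) ether of the Δ8 olefin, F5, and HF·pyridine as in step 13 removes both triethylsilyl groups, so the route is rejoined at 25.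

Step 18. The metal vinylidene may expel the propargylic C13 oxygen, which would lead to aromatisation to the 3-substituted furan with a free 9-hydroxyl, or the catalyst may stall on the hindered alkyne. The fallback sets out from 31 and builds the enol ether by hydration and elimination. Ruthenium-catalysed anti-Markovnikov hydration of the terminal alkyne (CpRu(MeCN)3PF6, 5,5′-bis(trifluoromethyl)-2,2′-bipyridine, NMP/H2O, rt) would give the C15 aldehyde, which closes with the C16 hydroxyl to the lactol, the 15-hydroxy-14,15-dihydro derivative of 32, F6. Mesylation with in situ elimination (MeSO2Cl, Et3N, CH2Cl2, −20 °C → rt) should then give the 2,3-dihydrofuran under basic conditions, and the route is rejoined at 32.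

**Further compounds**

F1 | step 12 | triethylsilyl ether of 22 | C=C[C@@](O[Si](CC)(CC)CC)(C#C[Si](C)(C)C)CO[Si](c1ccccc1)(c1ccccc1)C(C)(C)C
F2 | step 12 | primary iodide from F1 (iodine on C11) | ICC[C@@](O[Si](CC)(CC)CC)(C#C[Si](C)(C)C)CO[Si](c1ccccc1)(c1ccccc1)C(C)(C)C
F3 | step 12 | organocerium dichloride from F2 | Cl[Ce](Cl)CC[C@@](O[Si](CC)(CC)CC)(C#C[Si](C)(C)C)CO[Si](c1ccccc1)(c1ccccc1)C(C)(C)C
F4 | step 12 | C9 tertiary alcohol from addition of F3 to 13 (C9 configuration open) | C[C@@H]1[C@@H](O[Si](CC)(CC)CC)C[C@H]2C(C)(C)CCC[C@]2(C)C1(O)CC[C@@](O[Si](CC)(CC)CC)(C#C[Si](C)(C)C)CO[Si](c3ccccc3)(c3ccccc3)C(C)(C)C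
F5 | step 12 | 13-O-triethylsilyl ether of 24 | CC[Si](CC)(CC)O[C@H]1C[C@H]2C(C)(C)CCC[C@]2(C)C(CC[C@@](O[Si](CC)(CC)CC)(C#C[Si](C)(C)C)CO[Si](c3ccccc3)(c3ccccc3)C(C)(C)C)=C1C
F6 | step 18 | lactol, 15-hydroxy-14,15-dihydro derivative of 32 (C15 epimers) | CC(=O)O[C@@]1(C)C(=O)C[C@H]2C(C)(C)CCC[C@]2(C)[C@@]12CC[C@]1(CC(O)OC1)O2
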